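Singlet oxygen is used to cut both secondary C–O bonds of the seven-membered ring at once (daucane numbering, defined below). O6 and O9 stand 1,4 to each other on the α face, opposite the C1 methyl, with C7 and the methyl-bearing C8 between them, which is the signature of a cycloheptadiene endoperoxide. Sensitised singlet oxygen is therefore added across the C6=C7–C8=C9 diene of a trans-fused hydroazulene whose C4 tertiary alcohol is capped as a triethylsilyl ether. One suprafacial [4+2] event forms both C–O bonds, fixes C6 and C9 together and leaves C7=C8 for hydroxyl-directed installation of the C8 carbinol. The diene arises by conjugate addition, Grignard addition and rhodium-catalysed hydroacylation.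

Key step: step 10

Conventions and assumptions
- Numbering: five-membered ring C1(CH3)–C2–C3–C4(iPr, O)–C5(H); seven-membered ring C5–C6–C7–C8(CH3)–C9–C10–C1; β is the face of the C1 methyl. The target is (1R,4R,5S,6S,8R,9S): 1β-CH3, 4β-OH (4α-isopropyl), 5α-H, 6α-aroyloxy, 8α-OH (8β-CH3), 9α-OH.
- Consistency check: diene 15 and endoperoxide 16 carry the same C1, C4 and C5 configuration as the target, and both peroxide oxygens of 16 are α; no stereodescriptor needs correcting.
- Assumption: 4-(benzyloxy)benzoyl chloride 21 is purchased (otherwise one step from 4-(benzyloxy)benzoic acid with (COCl)2).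

Step 1
Reactants: 1 3-methylcyclopent-2-en-1-one; 2 2-methylbut-1-en-3-yne
Product: 5 triethyl({(3R)-3-methyl-3-[(1E)-3-methylbuta-1,3-dien-1-yl]cyclopent-1-en-1-yl}oxy)silane, via dienylalane 3 (not isolated), via aluminium enolate 4 (not isolated)
Conditions: 2, iBu2AlH, hexane, 55 °C; then 1, Cu(OTf)2 (5 mol%), chiral sulfonate-bearing NHC ligand (added as its Ag carbene complex, 2.5 mol%), THF, −30 °C; then Et3SiOTf, −78 → 0 °C
Reagents that add atoms: triethylsilyl trifluoromethanesulfonate CC[Si](CC)(CC)OS(=O)(=O)C(F)(F)F
Why: Thermal cis-hydroalumination of the terminal alkyne gives the (E)-dienylalane, and copper–carbene-catalysed enantioselective conjugate addition of an alkenylaluminium reagent to a β-methyl cyclic enone (a known reaction class) should create the quaternary C1 in the sense chosen by the ligand antipode, after which O-silylation of the regiodefined aluminium enolate fixes the C4=C5 enol ether and thereby the site of the next C–C bond.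

Step 2
Reactants: 5 silyl enol ether
Product: 6 (2S,3R)-2-(hydroxymethyl)-3-methyl-3-[(1E)-3-methylbuta-1,3-dien-1-yl]cyclopentan-1-one (CH2OH cis to CH3)
Conditions: 37% aq. HCHO, Yb(OTf)3 (10 mol%), THF, rt
Reagents that add atoms: formaldehyde C=O
Why: In this lanthanide-triflate-catalysed aqueous Mukaiyama aldol reaction (hydroxymethylation) at the enol ether carbon C5, formaldehyde should approach anti to the longer dienyl arm on the adjacent quaternary C1, which sets C5 with CH2OH cis to the C1 methyl (the trans ring-fusion relation of the target), and the minor C5 epimer is removed by chromatography at this stage.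

Step 3
Reactants: 6 hydroxymethyl ketone
Product: 7 (2S,3R)-3-methyl-3-[(1E)-3-methylbuta-1,3-dien-1-yl]-2-{[(triethylsilyl)oxy]methyl}cyclopentan-1-one
Conditions: Et3SiCl, imidazole, CH2Cl2, 0 °C
Reagents that add atoms: chlorotriethylsilane CC[Si](CC)(CC)Cl
Why: Standard silylation of the primary alcohol (silyl chloride/imidazole) blocks retro-aldol loss of formaldehyde in the Grignard step and installs a group that step 6 oxidises directly.

Step 4
Reactants: 7 silyloxymethyl ketone; 8 isopropylmagnesium chloride
Product: 9 (1R,2S,3R)-3-methyl-3-[(1E)-3-methylbuta-1,3-dien-1-yl]-1-(propan-2-yl)-2-{[(triethylsilyl)oxy]methyl}cyclopentan-1-ol (OH, CH2OSiEt3 and CH3 all cis)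
Conditions: iPrMgCl, CeCl3 (anhydrous), THF, −78 → 0 °C
Reagents that add atoms: none
Why: This CeCl3-promoted Grignard 1,2-addition, which suppresses enolisation and β-hydride reduction of the hindered ketone, should occur on the α face, anti to the adjacent C5 silyloxymethyl group, so that C4 is set with OH β (cis to C6) and isopropyl α.

Step 5
Reactants: 9 tertiary alcohol
Product: 10 bis(triethylsilyl) ether of 9 (tertiary C4–OSiEt3 and primary C6–OSiEt3; configuration unchanged)
Conditions: Et3SiOTf, 2,6-lutidine, CH2Cl2, −78 → 0 °C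
Reagents that add atoms: triethylsilyl trifluoromethanesulfonate CC[Si](CC)(CC)OS(=O)(=O)C(F)(F)F
Why: Silyl triflate/2,6-lutidine silylation of a hindered tertiary alcohol gives the C4 ether, which prevents retro-aldol cleavage and β-elimination in the β-oxy aldehyde and ketone that follow and removes a hydrogen-bond donor from the β face before the key step.

Step 6
Reactants: 10 bis-silyl ether
Product: 11 (1R,2R,5R)-2-methyl-2-[(1E)-3-methylbuta-1,3-dien-1-yl]-5-(propan-2-yl)-5-[(triethylsilyl)oxy]cyclopentane-1-carbaldehyde (CHO, CH3 and OSiEt3 cis)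
Conditions: (COCl)2, DMSO, CH2Cl2, −78 → −40 °C; then Et3N, −78 °C → rt
Reagents that add atoms: none
Why: In this Swern oxidation applied directly to a primary triethylsilyl ether, the chlorosulfonium reagent cleaves and oxidises the unhindered primary Si–O group in one pot while the tertiary silyl ether is inert, and the cold, brief exposure to amine should leave C5 (flanked by two quaternary carbons) unepimerised.

Step 7
Reactants: 11 dienyl aldehyde
Product: 12 4β-(triethylsilyloxy)dauc-8-en-6-one (trans-fused, 5α-H, 1β-CH3)
Conditions: [Rh(dppe)]ClO4 (10 mol%), ClCH2CH2Cl, 65 °C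
Reagents that add atoms: none
Why: In this intramolecular hydroacylation of a 4,6-dienal with cationic monovalent rhodium, aldehyde C–H oxidative addition and hydride transfer to C10 give an η3-allyl over C7–C8–C9 whose σ–π–σ isomerisation lets reductive elimination at C7 close the seven-membered ring with a cis C8=C9 bond, while the trans arrangement of CHO and dienyl on the cyclopentane disfavours the strained trans-fused five-membered ketone, and no stereocentre is created or disturbed under these neutral conditions.

Step 8
Reactants: 12 β,γ-unsaturated ketone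
Product: 14 4β-(triethylsilyloxy)dauca-6,8-dien-6-yl trifluoromethanesulfonate, via potassium dienolate 13 (not isolated)
Conditions: KHMDS, THF, −78 °C; then PhNTf2, −78 → 0 °C
Reagents that add atoms: N-phenylbis(trifluoromethanesulfonimide) O=S(=O)(N(c1ccccc1)S(=O)(=O)C(F)(F)F)C(F)(F)F
Why: Kinetic deprotonation at C7, which is both α to the ketone and allylic and far less hindered than C5, gives the linear dienolate, and O-sulfonylation (enol triflate formation) fixes the C6=C7–C8=C9 diene without affecting any stereocentre.

Step 9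
Reactants: 14 dienyl triflate
Product: 15 4β-(triethylsilyloxy)dauca-6,8-diene (trans-fused; precursor of the key step)
Conditions: Pd(OAc)2 (5 mol%), PPh3, Bu3N, HCO2H, DMF, 60 °C
Reagents that add atoms: none
Why: Palladium-catalysed formate reduction of an enol triflate (oxidative addition, formate exchange, decarboxylation to a palladium hydride, C–H reductive elimination) replaces OTf by H without moving the double bonds and tolerates the silyl ether.

Step 10
Reactants: 15 diene
Product: 16 6α,9α-epidioxy-4β-(triethylsilyloxy)dauc-7-ene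
Conditions: O2, tetraphenylporphyrin (cat.), visible light, CH2Cl2, −40 °C
Reagents that add atoms: dioxygen O=O
Why: Visible-light sensitisation gives singlet oxygen, which acts as a two-atom dienophile and adds suprafacially across the cisoid C6=C7–C8=C9 diene in a concerted [4+2] cycloaddition, the closest known reaction being endoperoxide formation from cyclohepta-1,3-dienes. The new 1,2-dioxine ring (C6–O–O–C9 bridged by C7=C8) closes by cycloaddition, not by an exo or endo cyclisation, so both C–O bonds must land on one face of the seven-membered ring. C6 and C9 are therefore set together, and their α configuration is controlled by the axial C1 methyl, which lies on the β face 1,3 to both diene termini, supported by the β-oriented C4 silyloxy group. The C4 oxygen is kept silylated because a free β-hydroxyl could steer the oxidant to the β face by hydrogen bonding, whereas the α face offers only H5 and the C4 isopropyl group, which sits outside the ring. The step needs face selectivity and cycloaddition-over-ene chemoselectivity; the ring-locked cisoid diene, low temperature and an apolar solvent should favour cycloaddition over hydrogen abstraction from the C8 methyl or C10.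

Step 11
Reactants: 16 endoperoxide
Product: 17 4β-(triethylsilyloxy)dauc-7-ene-6α,9α-diol
Conditions: thiourea, MeOH, rt
Reagents that add atoms: none
Why: Thiourea reduction of an endoperoxide cleaves only the O–O bond, so both C–O bonds and hence the 6α,9α relation are retained, and the neutral conditions avoid base-induced rearrangement of the peroxide.

Step 12
Reactants: 17 ene-diol
Product: 18 7α,8α-epoxy-4β-(triethylsilyloxy)daucane-6α,9α-diol
Conditions: VO(acac)2 (5 mol%), tBuOOH, CH2Cl2, 0 °C → rt
Reagents that add atoms: tert-butyl hydroperoxide CC(C)(C)OO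
Why: In this hydroxyl-directed vanadium-catalysed epoxidation both allylic hydroxyls (C6 and C9) are α and deliver the metal-bound peroxide to the α face of C7=C8, which sets C8 (oxygen α, methyl β) and C7.

Step 13
Reactants: 18 epoxy diol
Product: 19 4β-(triethylsilyloxy)daucane-6α,8α,9α-triol
Conditions: LiEt3BH, THF, 0 °C → rt; aq. NH4Cl
Reagents that add atoms: none
Why: Regioselective hydride opening of the trisubstituted epoxide by SN2 attack at the less substituted C7 from the β face leaves the C8–O bond intact, so the tertiary C8 hydroxyl keeps the α configuration, while both neighbouring hydroxyls are cis to the epoxide (no Payne rearrangement) and the silyl ether is inert.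

Step 14
Reactants: 19 triol
Product: 20 8α,9α-(isopropylidenedioxy)-4β-(triethylsilyloxy)daucan-6α-ol
Conditions: Me2C(OMe)2, PPTS (cat.), CH2Cl2, rt
Reagents that add atoms: 2,2-dimethoxypropane COC(C)(C)OC
Why: Acid-catalysed transketalisation should select the cis-1,2-diol at C8/C9 (fused dioxolane) over a bridged 1,3-dioxane across C6/C8, leaving C6–OH as the only free hydroxyl.

Step 15
Reactants: 20 acetonide alcohol; 21 4-(benzyloxy)benzoyl chloride
Product: 22 8α,9α-(isopropylidenedioxy)-4β-(triethylsilyloxy)daucan-6α-yl 4-(benzyloxy)benzoate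
Conditions: DMAP, Et3N, CH2Cl2, rt → 40 °C
Reagents that add atoms: none
Why: DMAP-catalysed acylation by the acid chloride through the acylpyridinium ion esterifies the single free secondary hydroxyl with retention at C6, the phenol being masked as a benzyl ether to prevent self-acylation.

Step 16
Reactants: 22 protected ester
Product: 24 4β,8α,9α-trihydroxydaucan-6α-yl 4-hydroxybenzoate (target), via phenol 23 (not isolated)
Conditions: H2 (1 atm), Pd/C, EtOAc–MeOH, rt; then 1 M HCl, rt
Reagents that add atoms: none
Why: Hydrogenolysis of the aryl benzyl ether over palladium (no C=C bond remains) followed in the same pot by mild acid hydrolysis of the acetonide and the tertiary silyl ether should release all four hydroxyls without touching the C6 ester or any stereocentre.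

Compound list
1 | 3-methylcyclopent-2-en-1-one | CC1=CC(=O)CC1 | starting material
2 | 2-methylbut-1-en-3-yne | C=C(C)C#C | starting material
3 | [(1E)-3-methylbuta-1,3-dien-1-yl]bis(2-methylpropyl)alumane | CC(C)C[Al](CC(C)C)/C=C/C(C)=C | intermediate
4 | diisobutylaluminium C4=C5 enolate of (S)-3-methyl-3-[(1E)-3-methylbuta-1,3-dien-1-yl]cyclopentanone | CC(C)C[Al](CC(C)C)OC1=C[C@@](C)(/C=C/C(C)=C)CC1 | intermediate
5 | triethyl({(3R)-3-methyl-3-[(1E)-3-methylbuta-1,3-dien-1-yl]cyclopent-1-en-1-yl}oxy)silane | CC[Si](CC)(CC)OC1=C[C@@](C)(/C=C/C(C)=C)CC1 | intermediate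
6 | (2S,3R)-2-(hydroxymethyl)-3-methyl-3-[(1E)-3-methylbuta-1,3-dien-1-yl]cyclopentan-1-one | O=C1CC[C@](C)(/C=C/C(C)=C)[C@H]1CO | intermediate
7 | (2S,3R)-3-methyl-3-[(1E)-3-methylbuta-1,3-dien-1-yl]-2-{[(triethylsilyl)oxy]methyl}cyclopentan-1-one | O=C1CC[C@](C)(/C=C/C(C)=C)[C@H]1CO[Si](CC)(CC)CC | intermediate
8 | isopropylmagnesium chloride | CC(C)[Mg]Cl | starting material
9 | (1R,2S,3R)-3-methyl-3-[(1E)-3-methylbuta-1,3-dien-1-yl]-1-(propan-2-yl)-2-{[(triethylsilyl)oxy]methyl}cyclopentan-1-ol | CC(C)[C@]1(O)CC[C@](C)(/C=C/C(C)=C)[C@H]1CO[Si](CC)(CC)CC | intermediate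
10 | bis(triethylsilyl) ether of 9 (tertiary and primary oxygens silylated) | CC(C)[C@]1(O[Si](CC)(CC)CC)CC[C@](C)(/C=C/C(C)=C)[C@H]1CO[Si](CC)(CC)CC | intermediate
11 | (1R,2R,5R)-2-methyl-2-[(1E)-3-methylbuta-1,3-dien-1-yl]-5-(propan-2-yl)-5-[(triethylsilyl)oxy]cyclopentane-1-carbaldehyde | CC(C)[C@]1(O[Si](CC)(CC)CC)CC[C@](C)(/C=C/C(C)=C)[C@H]1C=O | intermediate
12 | 4β-(triethylsilyloxy)dauc-8-en-6-one (trans-fused) | CC(C)[C@]1(O[Si](CC)(CC)CC)CC[C@]2(C)CC=C(C)CC(=O)[C@H]21 | intermediate
13 | potassium 4β-(triethylsilyloxy)dauca-6,8-dien-6-olate | CC(C)[C@]1(O[Si](CC)(CC)CC)CC[C@]2(C)CC=C(C)C=C([O-])[C@H]21.[K+] | intermediate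
14 | 4β-(triethylsilyloxy)dauca-6,8-dien-6-yl trifluoromethanesulfonate | CC(C)[C@]1(O[Si](CC)(CC)CC)CC[C@]2(C)CC=C(C)C=C(OS(=O)(=O)C(F)(F)F)[C@H]21 | intermediate
15 | 4β-(triethylsilyloxy)dauca-6,8-diene (trans-fused) | CC(C)[C@]1(O[Si](CC)(CC)CC)CC[C@]2(C)CC=C(C)C=C[C@H]21 | intermediate
16 | 6α,9α-epidioxy-4β-(triethylsilyloxy)dauc-7-ene | CC(C)[C@]1(O[Si](CC)(CC)CC)CC[C@]2(C)C[C@H](OO3)C(C)=C[C@H]3[C@H]21 | intermediate
17 | 4β-(triethylsilyloxy)dauc-7-ene-6α,9α-diol | CC(C)[C@]1(O[Si](CC)(CC)CC)CC[C@]2(C)C[C@H](O)C(C)=C[C@H](O)[C@H]21 | intermediate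
18 | 7α,8α-epoxy-4β-(triethylsilyloxy)daucane-6α,9α-diol | CC(C)[C@]1(O[Si](CC)(CC)CC)CC[C@]2(C)C[C@H](O)[C@]3(C)O[C@@H]3[C@H](O)[C@H]21 | intermediate
19 | 4β-(triethylsilyloxy)daucane-6α,8α,9α-triol | CC(C)[C@]1(O[Si](CC)(CC)CC)CC[C@]2(C)C[C@H](O)[C@](C)(O)C[C@H](O)[C@H]21 | intermediate
20 | 8α,9α-(isopropylidenedioxy)-4β-(triethylsilyloxy)daucan-6α-ol | CC(C)[C@]1(O[Si](CC)(CC)CC)CC[C@]2(C)C[C@@H]3OC(C)(C)O[C@]3(C)C[C@H](O)[C@H]21 | intermediate
21 | 4-(benzyloxy)benzoyl chloride | O=C(Cl)c1ccc(OCc2ccccc2)cc1 | starting material
22 | 8α,9α-(isopropylidenedioxy)-4β-(triethylsilyloxy)daucan-6α-yl 4-(benzyloxy)benzoate | CC(C)[C@]1(O[Si](CC)(CC)CC)CC[C@]2(C)C[C@@H]3OC(C)(C)O[C@]3(C)C[C@H](OC(=O)c4ccc(OCc5ccccc5)cc4)[C@H]21 | intermediate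
23 | 8α,9α-(isopropylidenedioxy)-4β-(triethylsilyloxy)daucan-6α-yl 4-hydroxybenzoate | CC(C)[C@]1(O[Si](CC)(CC)CC)CC[C@]2(C)C[C@@H]3OC(C)(C)O[C@]3(C)C[C@H](OC(=O)c4ccc(O)cc4)[C@H]21 | intermediate
24 | (3R,3aS,4S,6R,7S,8aR)-3,6,7-trihydroxy-6,8a-dimethyl-3-(propan-2-yl)decahydroazulen-4-yl 4-hydroxybenzoate (4β,8α,9α-trihydroxydaucan-6α-yl 4-hydroxybenzoate) | CC(C)[C@]1(O)CC[C@]2(C)C[C@H](O)[C@](C)(O)C[C@H](OC(=O)c3ccc(O)cc3)[C@H]21 | target

Total step count: 16. Longest linear sequence: 16 steps (1 and 2 to 24); compounds 8 and 21 are purchased.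

Steps most likely to fail: 10, 7 and 1.

Step 10. Singlet oxygen may be diverted into the ene pathway (hydrogen abstraction from the C8 methyl or C10, giving allylic hydroperoxides), or the discrimination between the α and β faces may be incomplete. The fallback gives up singlet oxygen and sets the three ring oxygens one after another. It sets out from ketone 12, which already carries O6. Osmium-catalysed syn-dihydroxylation (OsO4 cat., NMO, acetone–H2O) of C8=C9 from the α face, anti to the C1 methyl, should give the keto diol 8α,9α-dihydroxy-4β-(triethylsilyloxy)daucan-6-one F1. A Narasaka–Prasad reduction (Et2BOMe, then NaBH4, THF–MeOH, −78 °C) through the boron chelate between O8 and the C6 carbonyl should then give the 1,3-syn, i.e. 6α, alcohol. This is triol 19, where the route is rejoined; steps 8 to 13 are bypassed.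

Step 7. C–H activation may stall at the congested aldehyde, with loss of CO, or the allyl isomerisation needed before ring closure may be too slow. The fallback closes the ring by carbonyl coupling and sets out from bis-silyl ether 10. A 1,4-hydroboration with pinacolborane catalysed by Ni(cod)2 (zerovalent nickel) and PCy3 should put boron on C7 and hydrogen on C10, giving the (Z)-allylboronate F2, in which C8=C9 already has the geometry the ring requires. Oxidation with NaOH/H2O2 gives the (Z)-allylic alcohol F3. A Swern oxidation converts both the allylic alcohol and the primary triethylsilyl ether into the dialdehyde F4. Intramolecular McMurry coupling (TiCl3, Zn–Cu, DME, reflux, high dilution) then joins C6 and C7 as the C6=C7 double bond and returns to the route at diene 15.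

Step 1. The dienyl group may transfer poorly from aluminium, or enantioselectivity may erode through competing uncatalysed or 1,2-addition. The fallback exchanges the roles of the two C1 substituents and sets out from alane 3, made from 2 as before. Negishi coupling of 3 with purchased 3-bromocyclopent-2-en-1-one (O=C1C=C(Br)CC1; Pd(PPh3)4, zerovalent palladium, ZnCl2, THF) should give the dienyl enone 3-[(1E)-3-methylbuta-1,3-dien-1-yl]cyclopent-2-en-1-one F5. Copper–carbene-catalysed 1,4-addition of Me3Al (Cu(OTf)2, chiral NHC ligand of the appropriate antipode) then creates the same quaternary centre and gives the dimethylaluminium enolate F6. Trapping with Et3SiOTf returns to the route at silyl enol ether 5.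

Further compounds
F1 | step 10 | 8α,9α-dihydroxy-4β-(triethylsilyloxy)daucan-6-one | CC(C)[C@]1(O[Si](CC)(CC)CC)CC[C@]2(C)C[C@H](O)[C@](C)(O)CC(=O)[C@H]21
F2 | step 7 | (Z)-allylboronate: 10 with the C1 side chain changed to (2Z)-3-methyl-4-(4,4,5,5-tetramethyl-1,3,2-dioxaborolan-2-yl)but-2-en-1-yl | CC(C)[C@]1(O[Si](CC)(CC)CC)CC[C@](C)(C/C=C(/C)CB2OC(C)(C)C(C)(C)O2)[C@H]1CO[Si](CC)(CC)CC
F3 | step 7 | (Z)-allylic alcohol: 10 with the C1 side chain changed to (2Z)-4-hydroxy-3-methylbut-2-en-1-yl | CC(C)[C@]1(O[Si](CC)(CC)CC)CC[C@](C)(C/C=C(/C)CO)[C@H]1CO[Si](CC)(CC)CC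
F4 | step 7 | dialdehyde: 2-methyl-2-[(2Z)-3-methyl-4-oxobut-2-en-1-yl]-5-(propan-2-yl)-5-[(triethylsilyl)oxy]cyclopentane-1-carbaldehyde (ring configuration as in 11) | CC(C)[C@]1(O[Si](CC)(CC)CC)CC[C@](C)(C/C=C(/C)C=O)[C@H]1C=O
F5 | step 1 | 3-[(1E)-3-methylbuta-1,3-dien-1-yl]cyclopent-2-en-1-one | O=C1C=C(/C=C/C(C)=C)CC1
F6 | step 1 | dimethylaluminium C4=C5 enolate of (S)-3-methyl-3-[(1E)-3-methylbuta-1,3-dien-1-yl]cyclopentanone | C[Al](C)OC1=C[C@@](C)(/C=C/C(C)=C)CC1
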